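I began with a leftover: the tables gave target but not the starting material still in the flask, so I first had to guess what was left.

| setting | birch | maple | larch | flask |
|---|---|---|---|---|
| starting material | 0.12 M | 0.12 M | 0.24 M | 0.12 M |
| gas phase | 7.1 mM (held) | 7.1 mM (held) | 7.1 mM (held) | 7.1 mM (held) |
| protic impurity | 3.4 mM | 5.3 mM | 2.4 mM | 2.40 mM |
| remark | run made earlier | run made earlier | run made earlier |  |
| time |  |  |  | 20 min |

| run | time / min | target / % |
|---|---|---|
| birch | 0.833 | 5.1 |
| birch | 2.50 | 9.7 |
| birch | 5.00 | 18.8 |
| birch | 6.00 | 22.2 |
| birch | 10.0 | 29.3 |
| birch | 12.0 | 34.4 |
| birch | 15.0 | 39.1 |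
| maple | 2.50 | 10.2 |
| maple | 5.00 | 19.7 |
| maple | 6.00 | 22.0 |
| maple | 10.0 | 31.6 |
| maple | 12.0 | 35.3 |
| maple | 15.0 | 39.3 |
| larch | 1.33 | 5.5 |
| larch | 2.50 | 8.9 |
| larch | 5.00 | 17.8 |
| larch | 8.00 | 22.2 |
| larch | 15.0 | 37.8 |

(readings scatter by 1 percentage point)

- target at 20 min, in percent of the starting material charged
- the change that raises the amount of target at 20 min, in percent of the starting material charged most ("none" if none brings more than 2 percentage points) (Wednesday's / Friday's / none)
- amount of target at 20 min, in percent of the starting material charged, after Wednesday's

- Wednesday's: doubling the saturation concentration of gas phase, all else as stated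
- Friday's: doubling the transfer coefficient of the gas phase, all else as stated

- the numbers in the tables scatter by 1 percentage point (one standard deviation)
- at the start none of the gas phase is in solution

At 15.0 min, larch, with 0.24 M charged, read 37.8%, against 39.1% for birch with 0.12 M. The gap was about the scatter, so I took as the zero of my scale a pseudo-first-order loss of starting material, as if each bit lost became target. Maple, with impurity at 5.3 mM against birch's 3.4 mM, read 39.3% at that same time, a gap inside the scatter, so I set the impurity aside. From the mean reading at 5.00 min:

k = 0.0416 /min

line = 1 − exp(−k·t): 34.0% at 10.0 min, 46.4% at 15.0 min, 56.5% at 20 min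

But the readings ran below this line. So I divided the mean reading by the line and called the result the kept share:

0.895 at 10.0 min, 0.835 at 15.0 min

Holding the later value would have given 47.2%, but the share was falling. Continuing at the same pace:

share at 20 min = 0.774

target = 43.7%

This kept share at the asked time was my own estimate. One doubt stayed: k came from target itself, so the share measured against my scale and was no true yield. For Wednesday's I doubled k, which was untested, and the line became 81.0%, giving 62.7% at the same share.

The forecast gave 43.5% (41% to 46.5%), chose Wednesday's, and gave 62% (50% to 72%) after it, since “Doubling saturation should nearly double the rate”.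

The flask gave 45.4%. Wednesday's added 6.5 percentage points, reaching 52.0%, and Friday's added 1.8 points, below the margin of 2 points.

    2 dissolved gas → self-condensation product (k = 120 /M/min)
    dissolved gas + target → over-reacted product (k = 2.20 /M/min)
    gas phase ⇌ dissolved gas, rate k3*(csat - [dissolved gas]) (kL = 8.50 /min)
    target ⇌ isomer of the product (K = 0.340, k = 0.160 /min)
    starting material + dissolved gas → target (k = 9.90 /M/min)
    dissolved gas + protic impurity → quenched reagent (k = 17.0 /M/min)

The flask's kept share was 0.804, against my 0.774. After Wednesday's it was 0.642, lower than in the flask, so my figure stood too high. Target stood at 45.4% in the flask partly through the back reaction of isomer of the product to target, acting together with the hour of the reading: with that back reaction taken away target stood at 14.4%, and read at 200 min it stood at 12.6%. For the same flask stopped at 12 min, the line gave 39.3% and the share, read between my two values, 0.871, so 34.2%; that flask held 34.9%.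

The data stem from a simulated flask with constants of no real substance; the scatter is artificial.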